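## Retrosynthetic overview

1. C13–C14 is cut last: a Pd-catalysed B-alkyl Suzuki–Miyaura coupling joins the 9-BBN adduct of a terminal-alkene dioxolane to (1E,3E,5E)-1-iodoocta-1,3,5-triene, so the triene is introduced in the final step.
2. C2–C3: the acetic acid unit is added as a bis-silyl ketene acetal to the C3 peroxycarbenium ion of a 3-methoxy-1,2-dioxolane under chiral-anion control (sets C3).
3. The only ring, the 1,2-dioxolane, is formed by asymmetric hydroperoxidation and peroxyhemiketalisation of an (E)-β,β-dialkyl enone (sets C5), before the C3 side chain is attached.
4. C5–C6: the enone comes from a Pd-catalysed B-alkyl coupling of the (E)-enol triflate of acetylacetone with mono-hydroborated octa-1,7-diene.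
5. Side branches: the trienyl iodide from (2E,4E)-hepta-2,4-dienal (2 steps) and the ketene acetal from acetic acid (2 steps).

Assumption: the facial sense of the two new catalytic steps cannot be known in advance; the catalyst antipode named is the one assumed to give the stated face, and the other antipode (epi-quinidine amine; (R,R)-IDPi) is used if the sense is opposite.

The target is (3R,5R), with the two ring methyls cis. Atom numbering below follows the acid chain: C1 = CO2H, C3 and C5 = ring carbons, C14–C19 = triene.

## Route

**Step 1**
Reactants: 1 pentane-2,4-dione (acetylacetone)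
Product: 2 (E)-4-oxopent-2-en-2-yl trifluoromethanesulfonate (OTf trans to acetyl)
Conditions: Tf2O, 25% aq. Me4NOH, hexanes, 5 °C
Reagents that add atoms: triflic anhydride, O=S(=O)(OS(=O)(=O)C(F)(F)F)C(F)(F)F
Why: Stereoselective enol triflation; O-sulfonylation of the non-chelated tetraalkylammonium enolate gives the E enol triflate, as is established for β-keto esters, and any Z isomer is removed by chromatography.

**Step 2**
Reactants: 3 octa-1,7-diene (3 equiv); 2
Product: 4 (E)-4-methyldodeca-3,11-dien-2-one
Conditions: 3, 9-BBN, THF, 0 °C → rt; then 2, Pd(dppf)Cl2 (3 mol%), K3PO4, DMF/THF, 50 °C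
Reagents that add atoms: none
Why: B-alkyl Suzuki–Miyaura coupling; excess diene gives mono-hydroboration and leaves no B–H to reduce the ketone, and the activated vinyl triflate couples with retention of geometry to give the E enone with one terminal alkene kept as the later coupling handle.

**Step 3**
Reactants: 4
Product: 5 (5R)-3,5-dimethyl-5-(oct-7-en-1-yl)-1,2-dioxolan-3-ol (cyclic peroxyhemiketal, mixture of C3 anomers)
Conditions: 50% aq. H2O2 (3 equiv), 9-amino-9-deoxy-epi-quinine (10 mol%), Cl3CCO2H (20 mol%), dioxane, 30 °C
Reagents that add atoms: hydrogen peroxide, OO
Why: Proposed new method: iminium-catalysed asymmetric hydroperoxidation extended to an acyclic β,β-dialkyl enone to create a fully substituted C–OO stereocentre; the primary amine condenses with the ketone to an iminium ion, the protonated quinuclidine/trichloroacetate pair hydrogen-bonds H2O2 and delivers it to the Re face of the β-carbon (gives 5R), and hydrolysis followed by closure to the cyclic peroxyhemiketal makes the addition effectively irreversible and suppresses epoxide formation at 30 °C; the closest known reactions are the cinchona-amine-catalysed hydroperoxidation of β-monosubstituted enones to peroxyhemiketals and iminium-catalysed transfer hydrogenation of β,β-disubstituted enones, which shows that this enone class can be activated.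

**Step 4**
Reactants: 5
Product: 6 (5R)-3-methoxy-3,5-dimethyl-5-(oct-7-en-1-yl)-1,2-dioxolane (mixture of C3 epimers)
Conditions: MeOH, PPTS (cat.), rt
Reagents that add atoms: methanol, CO
Why: Acid-catalysed peroxyketal exchange at C3; the C5 tertiary dialkyl-peroxide carbon does not ionise under these conditions, and the C3 epimer mixture is irrelevant because C3 is ionised in step 7.

**Step 5**
Reactants: 7 acetic acid
Product: 8 tert-butyldimethylsilyl acetate
Conditions: TBSCl, Et3N, Et2O, 0 °C → rt; distil
Reagents that add atoms: tert-butyldimethylsilyl chloride, CC(C)(C)[Si](C)(C)Cl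
Why: Simple O-silylation of the carboxylic acid.

**Step 6**
Reactants: 8
Product: 9 1,1-bis(tert-butyldimethylsilyloxy)ethene (ketene bis-silyl acetal)
Conditions: LDA, THF, −78 °C; then TBSCl, DMPU, −78 °C → rt; distil
Reagents that add atoms: tert-butyldimethylsilyl chloride, CC(C)(C)[Si](C)(C)Cl
Why: Kinetic ester enolate formation and O-silylation give the bis-silyl ketene acetal, which delivers a CH2CO2Si unit so that no separate ester hydrolysis is needed later.

**Step 7**
Reactants: 6; 9 (1.5 equiv)
Product: 10 tert-butyldimethylsilyl 2-[(3R,5R)-3,5-dimethyl-5-(oct-7-en-1-yl)-1,2-dioxolan-3-yl]acetate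
Conditions: (S,S)-IDPi (BINOL-derived imidodiphosphorimidate, 3 mol%), toluene, −60 °C; Et3N quench
Reagents that add atoms: none (the C1–C2 unit comes from 9)
Why: Proposed new method: silylium/chiral-counteranion (IDPi) catalysed Mukaiyama-type addition to a ketone-derived cyclic peroxycarbenium ion; 9 silylates the IDPi acid, the silylium ion abstracts OMe from either C3 epimer of 6 to give one planar peroxycarbenium ion held as a contact ion pair in the confined chiral anion, and the ketene acetal attacks the Si face of C3 (anti to the C5 methyl, syn to the C5 chain) to give 3R and the cis-dimethyl ring, after which silyl transfer regenerates the catalyst; substrate bias is negligible (Me versus CH2R at C5) so the catalyst decides, and any (5S) material from step 3 becomes a separable trans diastereomer; the closest known reactions are the unselective TiCl4/SnCl4-mediated additions of silyl ketene acetals to 3-alkoxy-1,2-dioxolanes and IDPi-catalysed enantioselective additions of silyl nucleophiles to cyclic aliphatic oxocarbenium ions.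

**Step 8**
Reactants: 11 (2E,4E)-hepta-2,4-dienal
Product: 12 (3E,5E)-octa-3,5-dien-1-yne (volatile; carried on as a solution)
Conditions: TMSCHN2, LDA, THF, −78 °C; then 11, −78 °C → rt
Reagents that add atoms: (trimethylsilyl)diazomethane, C[Si](C)(C)C=[N+]=[N-]
Why: Colvin rearrangement (1,2-addition, Peterson-type elimination, alkylidene carbene 1,2-H shift) gives the terminal alkyne under aprotic conditions, which avoids the methoxide conjugate addition seen with enals under Ohira–Bestmann conditions and leaves both E alkenes intact.

**Step 9**
Reactants: 12
Product: 13 (1E,3E,5E)-1-iodoocta-1,3,5-triene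
Conditions: Cp2Zr(H)Cl, THF, rt, dark; then I2, −20 °C
Reagents that add atoms: iodine, II
Why: Hydrozirconation adds syn to the terminal alkyne with Zr at the terminus (faster than reaction at the internal diene), and iodinolysis with retention gives the 1E iodide as a single geometric isomer.

**Step 10**
Reactants: 10; 13
Product: 14 2-[(3R,5R)-5-[(9E,11E,13E)-hexadeca-9,11,13-trien-1-yl]-3,5-dimethyl-1,2-dioxolan-3-yl]acetic acid (target)
Conditions: 10, 9-BBN, THF, 0 °C → rt; then 13, Pd(dppf)Cl2 (5 mol%), AsPh3 (10 mol%), Cs2CO3, DMF/H2O, rt, dark; pH 4 work-up
Reagents that add atoms: none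
Why: B-alkyl Suzuki–Miyaura coupling; anti-Markovnikov hydroboration of the terminal alkene (the silyl ester and hindered di-tertiary peroxide are tolerated) followed by room-temperature sp3–sp2 coupling forms C13–C14 with retention of the iodide geometry, the aqueous carbonate cleaves the silyl ester in the same pot, and neither stereocentre is touched.

## Compound list

1 | pentane-2,4-dione | CC(=O)CC(C)=O | starting material
2 | (E)-4-oxopent-2-en-2-yl trifluoromethanesulfonate | C/C(OS(=O)(=O)C(F)(F)F)=C\C(C)=O | intermediate
3 | octa-1,7-diene | C=CCCCCC=C | starting material
4 | (E)-4-methyldodeca-3,11-dien-2-one | CC(=O)/C=C(\C)CCCCCCC=C | intermediate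
5 | (5R)-3,5-dimethyl-5-(oct-7-en-1-yl)-1,2-dioxolan-3-ol (C3 anomers) | C=CCCCCCC[C@]1(C)CC(C)(O)OO1 | intermediate
6 | (5R)-3-methoxy-3,5-dimethyl-5-(oct-7-en-1-yl)-1,2-dioxolane (C3 epimers) | C=CCCCCCC[C@]1(C)CC(C)(OC)OO1 | intermediate
7 | acetic acid | CC(=O)O | starting material
8 | tert-butyldimethylsilyl acetate | CC(=O)O[Si](C)(C)C(C)(C)C | intermediate
9 | 1,1-bis(tert-butyldimethylsilyloxy)ethene | C=C(O[Si](C)(C)C(C)(C)C)O[Si](C)(C)C(C)(C)C | intermediate
10 | tert-butyldimethylsilyl 2-[(3R,5R)-3,5-dimethyl-5-(oct-7-en-1-yl)-1,2-dioxolan-3-yl]acetate | C=CCCCCCC[C@]1(C)C[C@](C)(CC(=O)O[Si](C)(C)C(C)(C)C)OO1 | intermediate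
11 | (2E,4E)-hepta-2,4-dienal | CC/C=C/C=C/C=O | starting material
12 | (3E,5E)-octa-3,5-dien-1-yne | CC/C=C/C=C/C#C | intermediate
13 | (1E,3E,5E)-1-iodoocta-1,3,5-triene | CC/C=C/C=C/C=C/I | intermediate
14 | 2-[(3R,5R)-5-[(9E,11E,13E)-hexadeca-9,11,13-trien-1-yl]-3,5-dimethyl-1,2-dioxolan-3-yl]acetic acid | CC/C=C/C=C/C=C/CCCCCCCC[C@]1(C)C[C@](C)(CC(=O)O)OO1 | target

## Step count

Total steps: 10.
Longest linear sequence: 6 (steps 1, 2, 3, 4, 7, 10, from acetylacetone). The other branches are 5 steps (from octa-1,7-diene), 4 steps (from acetic acid) and 3 steps (from heptadienal).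

## Steps most likely to fail

1. **Step 3 (new asymmetric hydroperoxidation).** The risks are slow iminium formation or addition, E/Z scrambling through the dienamine that would erode ee (Me versus CH2R is a small difference), and epoxide formation.
   Fallback (known chemistry, stereospecific substitution instead of catalytic peroxidation), starting from enone 4:
   - CBS reduction to the allylic alcohol.
   - Hydroxyl-directed epoxidation.
   - Red-Al opening to the 1,3-diol.
   - Mesylation of the secondary alcohol and KOtBu closure to the 2,2,4-trisubstituted oxetane.
   - Opening at the tertiary carbon with ethereal H2O2 and catalytic TMSOTf, with inversion.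
   - Oxidation of the secondary carbinol, which gives 5.

2. **Step 7 (new chiral-anion-controlled peroxycarbenium addition).** The risks are insufficient facial control, or elimination or fragmentation of the cation.
   Fallback (known chemistry, separation instead of catalyst control): TiCl4-mediated addition of the silyl ketene acetal of S-ethyl thioacetate to 6, which is known for 3-alkoxy-1,2-dioxolanes and gives both C3 epimers. The (3R,5R) thioester is separated by chromatography or HPLC, carried through step 10, and hydrolysed at the end.

3. **Step 10 (hydroboration and Pd coupling next to the peroxide, with a sensitive triene).** The risks are O–O reduction by borane, arsine or Pd(0), and triene isomerisation.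
   Fallback (different union, sp2–sp2 at C15–C16, without an alkylborane in the presence of the peroxide):
   - Carry a TMS-capped terminal alkyne at C14–C15 through the sequence, using in step 2 the 9-BBN adduct of 1-(trimethylsilyl)dec-9-en-1-yne, made from 3 by hydroboration–iodination and alkynylation.
   - After the dioxolane is complete, desilylate and convert the alkyne to the (E)-vinyl iodide by hydrozirconation and iodination, which is precedented in the presence of cyclic peroxides.
   - Couple with (1E,3E)-hexa-1,3-dienylboronate (Suzuki) or the corresponding stannane (Stille).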